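    initiator + impurity → spent initiator (k1 = 12.9 L mol⁻¹ min⁻¹)
    free monomer → uncatalysed product (k2 = 1.25 × 10⁻⁴ min⁻¹)
    free monomer + living end → monomer in chains + living end, rate k3*[living end]*[free monomer] (k3 = 0.0682 L mol⁻¹ min⁻¹)
    free monomer + initiator → living end + monomer in chains (k4 = 0.00549 L mol⁻¹ min⁻¹)

free monomer 0.16 M; initiator 3.2 mM; impurity 1.6 mM; time 3.0 d

- the average divides the monomer in chains by the number of chains begun, living and dead together
- run time (flask): 3.0 d

- whether the average number of monomer units in a chain (chains begun, living or dead) reaches 7.0 by 3.0 d (yes / no)
- average number of monomer units in a chain (chains begun, living or dead) at 3.0 d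

Each initiator is counted once whatever happens to it: it stays initiator, becomes spent initiator or becomes a living end, so these three always add up to the charge, and since no end dies, chains begun equal living ends. At the charged concentrations the initiator's half-life against impurity, 0.56 h, is far shorter than its half-life against free monomer, 13.2 h, so the impurity first spends half of the charged initiator, and the remaining 50.0% can begin chains.

Beginning and growth are both first order in free monomer, so free monomer cancels when one rate law is divided by the other. The surviving initiator decays pseudo-first-order, and I count that decay on a clock x: the unbegun fraction of it is s = e^(−x), and b is the begun fraction. That division leaves g = k3/k4, the rate constant of growth over that of beginning, here 12.4, and the average length is one + g(x/b − one).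

The clock starts at 1.26 d⁻¹. The clock runs in proportion to free monomer, so the uncatalysed loss of free monomer, 1.25 × 10⁻⁴ min⁻¹, slows it, and growth raises that constant towards 2.34 × 10⁻⁴ min⁻¹, with every surviving initiator an end. Over 3.0 d these two constants cut the clock's rate by the factors 0.583 and 0.364. Accumulated, x lands between 2.39 and 2.93, which gives lengths from 21.2 to 27.1. I commit to the middle of x, 2.66, and so to 24.1; the length rises with x, and my low end is above 7.0, so my answer is yes.

The forecast answers yes and gives 23.7, within 21.5 to 26, reasoning that “it passes 7 comfortably and ends near 24”.

The simulated flask answers yes and gives 23.6, with the length of 7.0 reached at 0.702 d. Now use g at 30.0 d, when the flask holds 0.756% of its charged initiator. That makes s = 0.0151 and x = 4.19, so the length comes to 41.4. The same flask then has 40.8% of its charged free monomer in chains and 0.00158 M of living end, and their ratio is 41.4.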